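**Retrosynthetic overview**
- The 4-hydroxybenzoate, the cyclopentene epoxide and the anti placement of the C-7 oxygen relative to the C-5 hydroxyl are late adjustments on a trans-fused bicyclo[5.3.0]deca-2,5-diene 7-silyl ether; both oxygenations are hydroxyl-directed.
- The cyclopentene is opened by ring-closing metathesis to a trans vinyl/methallyl pair on a cycloheptene; the methallyl group is placed by 1,2-addition to an enal and anionic oxy-Cope rearrangement.
- The strategy rests on the seven-membered ring (azulene numbering): the run C-3a, C-8a, C-8 (two ring-fusion CH, then CH-isopropyl) is a vinylcarbene, and the run C-7, C-6, C-5, C-4 (CH–O, CH2, C(CH3)OH, CH2) is a 1-silyloxy-3-methylbutadiene. The C-7–C-8 bond is therefore made in a divinylcyclopropane Cope rearrangement and the C-3a–C-4 bond in the cyclopropanation.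
- Ring order: seven-membered ring (step 5), cyclopentene (step 11), a transient epoxide on the seven-membered ring (step 13), the final epoxide last (step 18).

Key step: step 5

Assumption: the enantioface preference of Rh2(R-DOSP)4 is taken from its cyclopropanations of styrene with aryl- and vinyldiazoacetates (donor group cis to the alkene substituent, ester trans); applied to diene 8 this gives cyclopropane 9 as drawn and hence (3S,4S)-10, and the mirror-image catalyst Rh2(S-DOSP)4 would be used if the sense proved opposite.

Convention: bicyclic compounds carry azulene numbering (C-1 to C-3 in the five-membered ring, C-3a, C-4 to C-8, C-8a); β is the face of the isopropyl group at C-8, α the other face.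

Step 1
Reactants: 1 3-methylbutanal; 2 malonic acid
Product: 4 (E)-5-methylhex-3-enoic acid, via alkylidenemalonic acid 3 (not isolated)
Conditions: Et3N, neat, 90 °C
Reagents that add atoms: none
Why: Deconjugative Knoevenagel (Doebner-type) condensation, in which alkylidenemalonic acid 3 isomerises under the amine conditions to the β,γ-unsaturated form and loses CO2, should give the (E)-alk-3-enoic acid.

Step 2
Reactants: 4 (E)-5-methylhex-3-enoic acid
Product: 5 methyl (E)-5-methylhex-3-enoate
Conditions: MeOH, H2SO4 (2 mol %), rt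
Reagents that add atoms: methanol, CO
Why: Fischer esterification under mild acid should leave the non-conjugated E alkene in place.

Step 3
Reactants: 5 methyl (E)-5-methylhex-3-enoate
Product: 6 methyl (E)-2-diazo-5-methylhex-3-enoate
Conditions: 4-AcNHC6H4SO2N3, DBU, MeCN, 0 °C
Reagents that add atoms: 4-acetamidobenzenesulfonyl azide, CC(=O)Nc1ccc(cc1)S(=O)(=O)N=[N+]=[N-]
Why: Regitz diazo transfer to the DBU-generated ester enolate at the allylic α-CH2 is the standard access to vinyldiazoacetates, and 6 is to be used at once because such compounds slowly cyclise to pyrazoles.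

Step 4
Reactants: 7 3-methylbut-2-enal
Product: 8 (E)-1-(tert-butyldimethylsilyloxy)-3-methylbuta-1,3-diene
Conditions: t-BuMe2SiOTf, Et3N, Et2O, 0 °C to rt
Reagents that add atoms: tert-butyldimethylsilyl trifluoromethanesulfonate, CC(C)(C)[Si](C)(C)OS(=O)(=O)C(F)(F)F
Why: O-Silylation of the enal followed by γ-deprotonation by the amine (dienol silyl ether formation) should give the conjugated diene with the E enol ether.

Step 5
Reactants: 6 methyl (E)-2-diazo-5-methylhex-3-enoate; 8 (E)-1-(tert-butyldimethylsilyloxy)-3-methylbuta-1,3-diene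
Product: 10 methyl (3S,4S)-4-(tert-butyldimethylsilyloxy)-6-methyl-3-(propan-2-yl)cyclohepta-1,5-diene-1-carboxylate, via cis-divinylcyclopropane 9 (not isolated)
Conditions: Rh2(R-DOSP)4 = dirhodium tetrakis[(R)-N-(4-dodecylphenylsulfonyl)prolinate] (1 mol %), pentane, −78 °C to rt, slow addition of 6 to 8 (3 equiv)
Reagents that add atoms: none
Why: Loss of N2 from 6 at the dirhodium catalyst gives a catalyst-bound donor-acceptor vinylcarbene, which cyclopropanates the 1,1-disubstituted terminal alkene of 8 (carbene carbon to the CH2 terminus) to give cis-divinylcyclopropane 9. Ring strain then drives a Cope rearrangement of 9 through the boat transition state at or below room temperature; the closest known reaction type is the tandem cyclopropanation/Cope rearrangement (formal [4+3] cycloaddition) of vinyldiazoacetates with 1-oxygenated butadienes under divalent rhodium carboxylate catalysis. The seven-membered ring is closed by this [3,3] sigmatropic ring expansion: the bond between the isopropyl-bearing and the silyloxy-bearing carbons forms as the cyclopropane bond between the two quaternary carbons breaks. The boat geometry turns the two E alkene termini into the cis C-3/C-4 pair, and the absolute sense is set by the prolinate catalyst in the cyclopropanation and carried over by the stereospecific Cope step. The step needs attack at the terminal alkene only, the silyloxyvinyl group cis to the carbene vinyl group, and one enantioface: the trans-disubstituted enol ether is inert to donor-acceptor carbenes, positive charge at the internal carbon is stabilised by the dienol ether, and the carbene places the unsaturated alkene substituent beside its vinyl donor and away from the ester.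

Step 6
Reactants: 10 methyl (3S,4S)-4-(tert-butyldimethylsilyloxy)-6-methyl-3-(propan-2-yl)cyclohepta-1,5-diene-1-carboxylate
Product: 11 [(3S,4S)-4-(tert-butyldimethylsilyloxy)-6-methyl-3-(propan-2-yl)cyclohepta-1,5-dien-1-yl]methanol
Conditions: (i-Bu)2AlH, CH2Cl2, −78 °C
Reagents that add atoms: none
Why: 1,2-Hydride reduction of the conjugated ester by the aluminium hydride should give the allylic alcohol and leave the silyl ether and both stereocentres untouched.

Step 7
Reactants: 11 [(3S,4S)-4-(tert-butyldimethylsilyloxy)-6-methyl-3-(propan-2-yl)cyclohepta-1,5-dien-1-yl]methanol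
Product: 12 (3S,4S)-4-(tert-butyldimethylsilyloxy)-6-methyl-3-(propan-2-yl)cyclohepta-1,5-diene-1-carbaldehyde
Conditions: MnO2, CH2Cl2, rt
Reagents that add atoms: none
Why: Allylic oxidation with MnO2 is selective for the primary allylic alcohol and neutral, so the γ-hydrogen/silyloxy array is not exposed to base.

Step 8
Reactants: 12 (3S,4S)-4-(tert-butyldimethylsilyloxy)-6-methyl-3-(propan-2-yl)cyclohepta-1,5-diene-1-carbaldehyde; 13 2-methylallylmagnesium chloride
Product: 14 1-[(3S,4S)-4-(tert-butyldimethylsilyloxy)-6-methyl-3-(propan-2-yl)cyclohepta-1,5-dien-1-yl]-3-methylbut-3-en-1-ol (both carbinol epimers)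
Conditions: THF, −78 °C
Reagents that add atoms: none
Why: Grignard 1,2-addition of the allylic reagent to the enal is fast at low temperature, and the new carbinol centre is erased in the next step, so both epimers serve.

Step 9
Reactants: 14 1-[(3S,4S)-4-(tert-butyldimethylsilyloxy)-6-methyl-3-(propan-2-yl)cyclohepta-1,5-dien-1-yl]-3-methylbut-3-en-1-ol
Product: 17 (1S,2S,3S,4S)-4-(tert-butyldimethylsilyloxy)-6-methyl-2-(2-methylprop-2-enyl)-3-(propan-2-yl)cyclohept-5-ene-1-carbaldehyde, via potassium alkoxide 15 (not isolated), via potassium enolate 16 (not isolated)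
Conditions: KH, 18-crown-6, THF, 0 °C to rt; then MeOH, rt
Reagents that add atoms: none
Why: Anionic oxy-Cope rearrangement of alkoxide 15 moves the methallyl group to the ring carbon next to CH-isopropyl (net conjugate methallylation) on the face opposite the cis isopropyl/silyloxy pair, one member of which must sit pseudoaxial on the β face, and protonation of enolate 16 followed by methoxide equilibration should set the formyl group trans to the new substituent.

Step 10
Reactants: 17 (1S,2S,3S,4S)-4-(tert-butyldimethylsilyloxy)-6-methyl-2-(2-methylprop-2-enyl)-3-(propan-2-yl)cyclohept-5-ene-1-carbaldehyde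
Product: 18 the 1-ethenyl analogue of 17 (CHO replaced by CH=CH2, the four stereocentres unchanged in space: vinyl, isopropyl and silyloxy β, methallyl α)
Conditions: Ph3PCH3Br, KOt-Bu, THF, 0 °C
Reagents that add atoms: methylenetriphenylphosphorane, C=P(c1ccccc1)(c1ccccc1)c1ccccc1, made in the flask from methyltriphenylphosphonium bromide, C[P+](c1ccccc1)(c1ccccc1)c1ccccc1.[Br-]
Why: Wittig methylenation with the non-stabilised ylide is fast at 0 °C, and the α centre already holds its more stable trans arrangement.

Step 11
Reactants: 18 the 1-ethenyl analogue of 17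
Product: 19 7β-(tert-butyldimethylsilyloxy)-2,5-dimethyl-8β-(propan-2-yl)-1,3a,4,7,8,8a-hexahydroazulene with H-3a α and H-8a β (trans ring fusion)
Conditions: second-generation Grubbs catalyst (H2IMes)(PCy3)Cl2Ru=CHPh (5 mol %), CH2Cl2, 40 °C
Reagents that add atoms: none
Why: Ring-closing metathesis between the vinyl group and the 1,1-disubstituted methallyl alkene closes the cyclopentene with loss of ethene, the trans side chains giving the trans ring fusion, while the trisubstituted ring alkene does not engage the ruthenium carbene.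

Step 12
Reactants: 19 the trans-fused bicyclic silyl ether
Product: 20 2,5-dimethyl-8β-(propan-2-yl)-1,3a,4,7,8,8a-hexahydroazulen-7β-ol (H-3a α, H-8a β)
Conditions: Bu4NF, THF, rt to 50 °C
Reagents that add atoms: none
Why: Fluoride-induced desilylation cleaves the Si–O bond and leaves both alkenes alone.

Step 13
Reactants: 20 the 7β-allylic alcohol
Product: 21 5β,6β-epoxy-2,5-dimethyl-8β-(propan-2-yl)-1,3a,4,5,6,7,8,8a-octahydroazulen-7β-ol
Conditions: VO(acac)2 (5 mol %), t-BuOOH, CH2Cl2, 0 °C to rt
Reagents that add atoms: tert-butyl hydroperoxide, CC(C)(C)OO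
Why: Hydroxyl-directed epoxidation through the vanadium alkoxide/peroxide complex is selective for the allylic-alcohol alkene over the isolated cyclopentene and delivers oxygen syn to the 7β-hydroxyl, as established for cyclohept-2-enols, which sets C-5 and C-6.

Step 14
Reactants: 21 the syn epoxy alcohol
Product: 22 2,5α-dimethyl-8β-(propan-2-yl)-1,3a,4,5,6,7,8,8a-octahydroazulene-5β,7β-diol (syn-1,3-diol)
Conditions: LiAlH4, THF, 0 °C to reflux
Reagents that add atoms: none
Why: Reductive epoxide opening by hydride in an SN2 manner at the less substituted carbon C-6, anti to the epoxide oxygen, should leave the oxygen on C-5 as the tertiary β-hydroxyl.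

Step 15
Reactants: 22 the syn-1,3-diol
Product: 23 5β-hydroxy-2,5α-dimethyl-8β-(propan-2-yl)-3a,4,5,6,8,8a-hexahydroazulen-7(1H)-one
Conditions: Dess–Martin periodinane, pyridine, CH2Cl2, 0 °C to rt
Reagents that add atoms: none
Why: Dess–Martin oxidation converts only the secondary alcohol under buffered non-basic conditions, which should avoid retro-aldol cleavage, dehydration and epimerisation at C-8.

Step 16
Reactants: 23 the β-hydroxy ketone
Product: 24 2,5α-dimethyl-8β-(propan-2-yl)-1,3a,4,5,6,7,8,8a-octahydroazulene-5β,7α-diol (anti-1,3-diol)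
Conditions: Me4NBH(OAc)3, MeCN/AcOH, −20 °C
Reagents that add atoms: none
Why: Evans–Saksena hydroxyl-directed reduction places the borohydride on the tertiary 5β-oxygen by ligand exchange and delivers hydride intramolecularly to the β face of the ketone, which should give the 7α-alcohol, anti to the C-5 hydroxyl and trans to isopropyl.

Step 17
Reactants: 24 the anti-1,3-diol; 25 4-acetoxybenzoic acid
Product: 26 5β-hydroxy-2,5α-dimethyl-8β-(propan-2-yl)-1,3a,4,5,6,7,8,8a-octahydroazulen-7α-yl 4-acetoxybenzoate
Conditions: DCC, DMAP, CH2Cl2, 0 °C to rt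
Reagents that add atoms: none
Why: Steglich esterification acylates the secondary hydroxyl and leaves the tertiary one free on steric grounds, the phenol being masked as its acetate so that it cannot compete.

Step 18
Reactants: 26 the 4-acetoxybenzoate
Product: 27 2β,3β-epoxy-5β-hydroxy-2α,5α-dimethyl-8β-(propan-2-yl)decahydroazulen-7α-yl 4-acetoxybenzoate
Conditions: VO(acac)2 (10 mol %), t-BuOOH, CH2Cl2, rt
Reagents that add atoms: tert-butyl hydroperoxide, CC(C)(C)OO
Why: Hydroxyl-directed epoxidation by the vanadium alkoxide of the tertiary 5β-hydroxyl, which is bishomoallylic to C-2=C-3 and sits above the cyclopentene face turned towards C-4, should deliver the peroxide oxygen to that face and give the 2β,3β-epoxide.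

Step 19
Reactants: 27 the epoxy 4-acetoxybenzoate
Product: 28 target CNP0245441.1, 2β,3β-epoxy-5β-hydroxy-2α,5α-dimethyl-8β-(propan-2-yl)decahydroazulen-7α-yl 4-hydroxybenzoate (C-2 R, C-3 S, C-3a S, C-5 R, C-7 S, C-8 S, C-8a R)
Conditions: NH3, MeOH, 0 °C
Reagents that add atoms: none
Why: Ammonolysis cleaves the activated phenolic acetate much faster than the hindered secondary benzoate and should not open the trisubstituted epoxide in the cold.

**Compound list**
1 | 3-methylbutanal | CC(C)CC=O | starting material
2 | malonic acid | OC(=O)CC(=O)O | starting material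
3 | 2-(3-methylbutylidene)propanedioic acid | CC(C)CC=C(C(=O)O)C(=O)O | intermediate
4 | (E)-5-methylhex-3-enoic acid | CC(C)/C=C/CC(=O)O | intermediate
5 | methyl (E)-5-methylhex-3-enoate | COC(=O)C/C=C/C(C)C | intermediate
6 | methyl (E)-2-diazo-5-methylhex-3-enoate | COC(=O)C(=[N+]=[N-])/C=C/C(C)C | intermediate
7 | 3-methylbut-2-enal | CC(C)=CC=O | starting material
8 | (E)-1-(tert-butyldimethylsilyloxy)-3-methylbuta-1,3-diene | C=C(C)/C=C/O[Si](C)(C)C(C)(C)C | intermediate
9 | methyl (1R,2R)-2-[(E)-2-(tert-butyldimethylsilyloxy)ethenyl]-2-methyl-1-[(E)-3-methylbut-1-enyl]cyclopropane-1-carboxylate (the two alkenyl groups cis) | COC(=O)[C@@]1(/C=C/C(C)C)C[C@]1(C)/C=C/O[Si](C)(C)C(C)(C)C | intermediate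
10 | methyl (3S,4S)-4-(tert-butyldimethylsilyloxy)-6-methyl-3-(propan-2-yl)cyclohepta-1,5-diene-1-carboxylate | CC(C)[C@H]1C=C(C(=O)OC)CC(C)=C[C@H]1O[Si](C)(C)C(C)(C)C | intermediate
11 | [(3S,4S)-4-(tert-butyldimethylsilyloxy)-6-methyl-3-(propan-2-yl)cyclohepta-1,5-dien-1-yl]methanol | CC(C)[C@H]1C=C(CO)CC(C)=C[C@H]1O[Si](C)(C)C(C)(C)C | intermediate
12 | (3S,4S)-4-(tert-butyldimethylsilyloxy)-6-methyl-3-(propan-2-yl)cyclohepta-1,5-diene-1-carbaldehyde | CC(C)[C@H]1C=C(C=O)CC(C)=C[C@H]1O[Si](C)(C)C(C)(C)C | intermediate
13 | 2-methylallylmagnesium chloride | CC(=C)C[Mg]Cl | starting material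
14 | 1-[(3S,4S)-4-(tert-butyldimethylsilyloxy)-6-methyl-3-(propan-2-yl)cyclohepta-1,5-dien-1-yl]-3-methylbut-3-en-1-ol, both carbinol epimers | CC(C)[C@H]1C=C(C(O)CC(C)=C)CC(C)=C[C@H]1O[Si](C)(C)C(C)(C)C | intermediate
15 | potassium alkoxide of 14 | CC(C)[C@H]1C=C(C([O-])CC(C)=C)CC(C)=C[C@H]1O[Si](C)(C)C(C)(C)C.[K+] | intermediate
16 | potassium enolate of aldehyde 17 (methallyl α, isopropyl and silyloxy β) | CC(C)[C@H]1[C@H](CC(C)=C)C(=C[O-])CC(C)=C[C@H]1O[Si](C)(C)C(C)(C)C.[K+] | intermediate
17 | (1S,2S,3S,4S)-4-(tert-butyldimethylsilyloxy)-6-methyl-2-(2-methylprop-2-enyl)-3-(propan-2-yl)cyclohept-5-ene-1-carbaldehyde | CC(C)[C@H]1[C@H](CC(C)=C)[C@@H](C=O)CC(C)=C[C@H]1O[Si](C)(C)C(C)(C)C | intermediate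
18 | 1-ethenyl analogue of 17 (vinyl, isopropyl and silyloxy β, methallyl α) | CC(C)[C@H]1[C@H](CC(C)=C)[C@@H](C=C)CC(C)=C[C@H]1O[Si](C)(C)C(C)(C)C | intermediate
19 | 7β-(tert-butyldimethylsilyloxy)-2,5-dimethyl-8β-(propan-2-yl)-1,3a,4,7,8,8a-hexahydroazulene, H-3a α, H-8a β | CC(C)[C@H]1[C@@H]2CC(C)=C[C@H]2CC(C)=C[C@H]1O[Si](C)(C)C(C)(C)C | intermediate
20 | 2,5-dimethyl-8β-(propan-2-yl)-1,3a,4,7,8,8a-hexahydroazulen-7β-ol | CC(C)[C@H]1[C@@H]2CC(C)=C[C@H]2CC(C)=C[C@H]1O | intermediate
21 | 5β,6β-epoxy-2,5-dimethyl-8β-(propan-2-yl)-1,3a,4,5,6,7,8,8a-octahydroazulen-7β-ol | CC(C)[C@H]1[C@@H]2CC(C)=C[C@H]2C[C@@]3(C)O[C@H]3[C@H]1O | intermediate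
22 | 2,5α-dimethyl-8β-(propan-2-yl)-1,3a,4,5,6,7,8,8a-octahydroazulene-5β,7β-diol | CC(C)[C@H]1[C@@H]2CC(C)=C[C@H]2C[C@@](C)(O)C[C@H]1O | intermediate
23 | 5β-hydroxy-2,5α-dimethyl-8β-(propan-2-yl)-3a,4,5,6,8,8a-hexahydroazulen-7(1H)-one | CC(C)[C@H]1[C@@H]2CC(C)=C[C@H]2C[C@@](C)(O)CC1=O | intermediate
24 | 2,5α-dimethyl-8β-(propan-2-yl)-1,3a,4,5,6,7,8,8a-octahydroazulene-5β,7α-diol | CC(C)[C@H]1[C@@H]2CC(C)=C[C@H]2C[C@@](C)(O)C[C@@H]1O | intermediate
25 | 4-acetoxybenzoic acid | CC(=O)Oc1ccc(cc1)C(=O)O | starting material
26 | 5β-hydroxy-2,5α-dimethyl-8β-(propan-2-yl)-1,3a,4,5,6,7,8,8a-octahydroazulen-7α-yl 4-acetoxybenzoate | CC(C)[C@H]1[C@@H]2CC(C)=C[C@H]2C[C@@](C)(O)C[C@@H]1OC(=O)c1ccc(OC(C)=O)cc1 | intermediate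
27 | 2β,3β-epoxy-5β-hydroxy-2α,5α-dimethyl-8β-(propan-2-yl)decahydroazulen-7α-yl 4-acetoxybenzoate | CC(C)[C@H]1[C@@H]2C[C@@]3(C)O[C@H]3[C@H]2C[C@@](C)(O)C[C@@H]1OC(=O)c1ccc(OC(C)=O)cc1 | intermediate
28 | CNP0245441.1, 2β,3β-epoxy-5β-hydroxy-2α,5α-dimethyl-8β-(propan-2-yl)decahydroazulen-7α-yl 4-hydroxybenzoate | CC(C)[C@H]1[C@@H]2C[C@@]3(C)O[C@H]3[C@H]2C[C@@](C)(O)C[C@@H]1OC(=O)c1ccc(O)cc1 | target

Total step count: 19
Longest linear sequence: 18 steps (steps 1 to 3 and 5 to 19, from 3-methylbutanal)

**Steps most likely to fail**

Step 5. The carbene transfer may show poor enantioface selection on the 1,1-disubstituted alkene, or leak to the trans-divinylcyclopropane, which rearranges only on heating and can give other products. The fallback moves stereocontrol from the catalyst to a covalently bound auxiliary and sets out from acid 4. Esterification with (R)-pantolactone (DCC, DMAP, CH2Cl2) should give (R)-pantolactonyl (E)-5-methylhex-3-enoate F1. Diazo transfer (4-acetamidobenzenesulfonyl azide, DBU, MeCN) should give (R)-pantolactonyl (E)-2-diazo-5-methylhex-3-enoate F2. Decomposition of F2 by the achiral catalyst dirhodium tetraoctanoate Rh2(O2CC7H15)4 in pentane with diene 8 should give the pantolactonyl (3S,4S)-cycloheptadienecarboxylate F3, the lactone carbonyl shielding one face of the carbene. Diastereomers of F3 are separable by chromatography, so incomplete induction costs material but not enantiomeric purity; which pantolactone enantiomer is the matched one has to be settled on F3. Reduction of F3 with (i-Bu)2AlH removes the auxiliary and comes back to the route at allylic alcohol 11.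

Step 16. Intramolecular hydride delivery from the tertiary alkoxyborohydride, which must come in on the face of the neighbouring isopropyl group, may be outrun by external attack from the α face (returning syn-diol 22), or the β-hydroxy ketone may cleave by retro-aldol reaction. The fallback inverts C-7 without passing through the ketone and sets out from syn-diol 22. Mitsunobu reaction with 4-nitrobenzoic acid (PPh3, DIAD, toluene), as used to invert menthol-type alcohols, should give the inverted 5β-hydroxy-7α-yl 4-nitrobenzoate F4; the tertiary hydroxyl lies on the same face as the leaving group and cannot displace it. Methanolysis (K2CO3, MeOH) then comes back to the route at anti-diol 24, replacing steps 15 and 16.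

Step 18. The tertiary hydroxyl may be too remote to hold the vanadium peroxide over the cyclopentene, so that oxygen adds without facial preference or from the exposed α face. The fallback replaces substrate direction by reagent control and sets out from 26. It uses the Shi epoxidation: the dioxirane from KHSO5 (as the triple salt 2KHSO5·KHSO4·K2SO4) and the enantiomer of the fructose-derived ketone (obtainable from L-sorbose), K2CO3 buffer, MeCN/dimethoxymethane/H2O, 0 °C. The spiro transition state, read by analogy with 1-substituted cycloalkenes, predicts attack on the β face. It comes back to the route at 27; any loss of the phenolic acetate at the buffered pH only anticipates step 19. No new compound lies on this path.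

**Further compounds**
F1 | step 5 | (R)-pantolactonyl (E)-5-methylhex-3-enoate | CC(C)/C=C/CC(=O)O[C@H]1C(=O)OCC1(C)C
F2 | step 5 | (R)-pantolactonyl (E)-2-diazo-5-methylhex-3-enoate | CC(C)/C=C/C(=[N+]=[N-])C(=O)O[C@H]1C(=O)OCC1(C)C
F3 | step 5 | (R)-pantolactonyl (3S,4S)-4-(tert-butyldimethylsilyloxy)-6-methyl-3-(propan-2-yl)cyclohepta-1,5-diene-1-carboxylate | CC(C)[C@H]1C=C(C(=O)O[C@H]2C(=O)OCC2(C)C)CC(C)=C[C@H]1O[Si](C)(C)C(C)(C)C
F4 | step 16 | 5β-hydroxy-2,5α-dimethyl-8β-(propan-2-yl)-1,3a,4,5,6,7,8,8a-octahydroazulen-7α-yl 4-nitrobenzoate | CC(C)[C@H]1[C@@H]2CC(C)=C[C@H]2C[C@@](C)(O)C[C@@H]1OC(=O)c1ccc(cc1)[N+](=O)[O-]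
F0 | step 18 | none | none
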